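**Retrosynthetic overview**
1. Target ⇒ its 5,7-bis(MOM) ether; the acetals survive organolithium chemistry and come off under acid mild enough for the prenyl group.
2. Ring C (O1–C2–C3–C4 plus C4a/C8a) ⇒ two-atom ring expansion of a (4S)-4-aryl-oxetan-2-one: O1–C2–C3–C4 is the β-lactone ring, and an ortho-fluoro aryllithium inserts C4a and C8a into its acyl–O bond (C4–C4a by acyl substitution, O1–C8a by SNAr).
3. Enabling feature: in ring C, O1 and the C4 carbonyl are 1,3-related across C2–C3 (a β-lactone retron). On ring A, the acyl-bearing C4a lies between C8a (which carries only O1) and the oxygenated C5, so C4a maps onto C–Li flanked by OMOM and C8a onto C–F. C2, the only stereocentre, never loses its C–O bond.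
4. β-Lactone ⇒ catalytic asymmetric ketene–aldehyde [2+2] on 7-prenylbenzofuran-5-carbaldehyde ⇒ Stille prenylation of 7-bromobenzofuran-5-carbaldehyde ⇒ Sonogashira/annulation of 3-bromo-4-hydroxy-5-iodobenzaldehyde. Arene partner ⇒ 5-fluororesorcinol (MOM protection, NBS).
5. Ring order: furan ring of the benzofuran → oxetanone → pyranone (grown from the oxetanone, last); ring A is bought intact.

Key step: step 8

Assumption: 5-fluorobenzene-1,3-diol is taken as a catalogue compound; if it is not, BBr3 demethylation of 1-fluoro-3,5-dimethoxybenzene supplies it.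

**Route**

Step 1
Reactants: 1 3-bromo-4-hydroxybenzaldehyde
Product: 2 3-bromo-4-hydroxy-5-iodobenzaldehyde
Conditions: NIS, TsOH·H2O (cat.), MeCN, rt
Reagents that add atoms: N-iodosuccinimide O=C1CCC(=O)N1I
Why: Electrophilic aromatic iodination, which can only go to the one free position ortho to the phenol because the para position carries the formyl group.

Step 2
Reactants: 2 3-bromo-4-hydroxy-5-iodobenzaldehyde
Product: 4 7-bromo-2-(trimethylsilyl)-1-benzofuran-5-carbaldehyde, via alkynylphenol 3 (not isolated)
Conditions: Me3SiC≡CH, PdCl2(PPh3)2 (cat.), CuI (cat.), Et3N, DMF, rt → 60 °C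
Reagents that add atoms: ethynyltrimethylsilane C#C[Si](C)(C)C
Why: Sonogashira coupling at the C–I bond (oxidative addition far faster than at C–Br) followed in the same pot by copper/base-promoted 5-endo-dig attack of the ortho phenol on the alkyne (heteroannulation), which should place the silyl group at C2 of the new furan ring.

Step 3
Reactants: 4 7-bromo-2-(trimethylsilyl)-1-benzofuran-5-carbaldehyde
Product: 5 7-bromo-1-benzofuran-5-carbaldehyde
Conditions: TBAF·3H2O, THF, 0 °C
Reagents that add atoms: none
Why: Fluoride-mediated protodesilylation of the 2-silylbenzofuran (attack at silicon, protonation at C2 by water), which should leave the aldehyde and the aryl bromide untouched.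

Step 4
Reactants: 5 7-bromo-1-benzofuran-5-carbaldehyde
Product: 6 7-(3-methylbut-2-en-1-yl)-1-benzofuran-5-carbaldehyde
Conditions: prenylSnBu3, Pd(PPh3)4 (cat.), DMF, 90 °C
Reagents that add atoms: tributyl(3-methylbut-2-en-1-yl)stannane CC(C)=CC[Sn](CCCC)(CCCC)CCCC
Why: Stille cross-coupling of the aryl bromide with the prenylstannane, expected to give the linear prenyl arene by reductive elimination at the less hindered allyl terminus under neutral conditions that the aldehyde tolerates.

Step 5
Reactants: 6 7-(3-methylbut-2-en-1-yl)-1-benzofuran-5-carbaldehyde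
Product: 8 (4S)-4-[7-(3-methylbut-2-en-1-yl)-1-benzofuran-5-yl]oxetan-2-one, via ketene 7 (not isolated)
Conditions: AcCl, iPr2NEt, O-TMS-quinidine (10 mol %), LiClO4, CH2Cl2/Et2O, −78 °C
Reagents that add atoms: acetyl chloride CC(Cl)=O
Why: Cinchona alkaloid/Lewis acid-catalysed acyl halide–aldehyde cyclocondensation (catalytic asymmetric ketene–aldehyde [2+2]): the alkaloid-bound ammonium enolate of ketene 7 adds to one face of the lithium-activated aldehyde and the aldolate lactonises, the quinidine-derived catalyst being the pseudoenantiomer expected to give the 4S lactone (the quinine analogue gives the antipode), so the stereocentre of the target is set here and its configuration should be confirmed before step 8.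

Step 6
Reactants: 9 5-fluorobenzene-1,3-diol
Product: 10 1-fluoro-3,5-bis(methoxymethoxy)benzene
Conditions: MOMCl, iPr2NEt, CH2Cl2, 0 °C → rt
Reagents that add atoms: chloromethyl methyl ether COCCl
Why: Williamson-type O-alkylation of both phenols, MOM being chosen because it is inert to organolithium reagents and is removed at the end by mild acid.

Step 7
Reactants: 10 1-fluoro-3,5-bis(methoxymethoxy)benzene
Product: 11 2-bromo-1-fluoro-3,5-bis(methoxymethoxy)benzene
Conditions: NBS (1.0 equiv), MeCN, 0 °C → rt
Reagents that add atoms: N-bromosuccinimide O=C1CCC(=O)N1Br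
Why: Electrophilic aromatic bromination, which in 1,3-dialkoxybenzenes goes para to one alkoxy group and ortho to the other, here the position next to fluorine, the site between the two OMOM groups being the hindered one.

Step 8
Reactants: 11 2-bromo-1-fluoro-3,5-bis(methoxymethoxy)benzene; 8 (4S)-4-[7-(3-methylbut-2-en-1-yl)-1-benzofuran-5-yl]oxetan-2-one
Product: 14 (2S)-5,7-bis(methoxymethoxy)-2-[7-(3-methylbut-2-en-1-yl)-1-benzofuran-5-yl]-2,3-dihydro-4H-chromen-4-one, via aryllithium 12 (not isolated), via lithium keto-alkoxide 13 (not isolated)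
Conditions: 11, n-BuLi (0.98 equiv), THF, −78 °C; cannulated into 8, THF, −78 °C; then DMPU, −78 °C → rt
Reagents that add atoms: none
Why: Bromine–lithium exchange turns 11 into the ortho-fluoro aryllithium 12, a 1,2-arylene of fixed polarity (carbanion at the future C4a, leaving group at the future C8a) that adds to the strained lactone carbonyl of 8 with acyl–oxygen cleavage and so frees the ring oxygen as alkoxide 13. This alkoxide displaces the ortho fluoride by SNAr (addition–elimination through a Meisenheimer intermediate activated by the new ortho ketone), a six-membered closure at the arene carbon (formally 6-exo-trig) that completes the net insertion of two aryl carbons into the C(acyl)–O bond, a 4→6 ring expansion in which all four lactone ring atoms end in the pyranone. The closest known reaction types are the acyl–oxygen opening of β-lactones by organolithium reagents to β-hydroxy ketones, the SNAr closure of o-fluoroaryl β-hydroxy ketones to chroman-4-ones and, for the expansion logic as a whole (a nucleophile opens the ring and the freed ring heteroatom closes on the reagent carbon with loss of a leaving group), the Corey–Chaykovsky expansion of epoxides to oxetanes. No stereocentre is made: C4 of the lactone becomes C2 of the flavanone with its C–O bond untouched, so 4S is carried over as 2S. The step needs attack at the acyl carbon and not at the benzylic carbon or at acidic C–H (lactone α-CH2, benzofuran C2–H), which the hard aryllithium, −78 °C, inverse addition and a slight deficit of n-BuLi should secure; a single addition, which the two ortho substituents flanking the ketone of 13 should enforce; and ring closure faster than retro-aldol cleavage of 13, for which DMPU is added and heating is avoided. The regiochemistry on ring A cannot go astray because it is written into 12 (Li between F and OMOM).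

Step 9
Reactants: 14 (2S)-5,7-bis(methoxymethoxy)-2-[7-(3-methylbut-2-en-1-yl)-1-benzofuran-5-yl]-2,3-dihydro-4H-chromen-4-one
Product: 15 abyssinoflavanone VI
Conditions: conc. HCl (aq., few equiv), MeOH, rt → 40 °C
Reagents that add atoms: none
Why: Acid-catalysed acetal methanolysis of both MOM ethers, under which the prenyl group has no ortho phenol to cyclise onto and the flavanone C2–O bond should not ionise, so the 2S configuration is kept.

**Compound list**
1 | 3-bromo-4-hydroxybenzaldehyde | O=Cc1ccc(O)c(Br)c1 | starting material
2 | 3-bromo-4-hydroxy-5-iodobenzaldehyde | O=Cc1cc(Br)c(O)c(I)c1 | intermediate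
3 | 3-bromo-4-hydroxy-5-[(trimethylsilyl)ethynyl]benzaldehyde (not isolated) | O=Cc1cc(Br)c(O)c(C#C[Si](C)(C)C)c1 | intermediate
4 | 7-bromo-2-(trimethylsilyl)-1-benzofuran-5-carbaldehyde | O=Cc1cc(Br)c2oc([Si](C)(C)C)cc2c1 | intermediate
5 | 7-bromo-1-benzofuran-5-carbaldehyde | O=Cc1cc(Br)c2occc2c1 | intermediate
6 | 7-(3-methylbut-2-en-1-yl)-1-benzofuran-5-carbaldehyde | CC(C)=CCc1cc(C=O)cc2ccoc12 | intermediate
7 | ketene (not isolated) | C=C=O | intermediate
8 | (4S)-4-[7-(3-methylbut-2-en-1-yl)-1-benzofuran-5-yl]oxetan-2-one | CC(C)=CCc1cc([C@@H]2CC(=O)O2)cc2ccoc12 | intermediate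
9 | 5-fluorobenzene-1,3-diol | Oc1cc(O)cc(F)c1 | starting material
10 | 1-fluoro-3,5-bis(methoxymethoxy)benzene | COCOc1cc(F)cc(OCOC)c1 | intermediate
11 | 2-bromo-1-fluoro-3,5-bis(methoxymethoxy)benzene | COCOc1cc(OCOC)c(Br)c(F)c1 | intermediate
12 | [2-fluoro-4,6-bis(methoxymethoxy)phenyl]lithium (not isolated) | COCOc1cc(OCOC)c([Li])c(F)c1 | intermediate
13 | lithium (1S)-3-[2-fluoro-4,6-bis(methoxymethoxy)phenyl]-1-[7-(3-methylbut-2-en-1-yl)-1-benzofuran-5-yl]-3-oxopropan-1-olate (not isolated) | CC(C)=CCc1cc([C@@H](O[Li])CC(=O)c2c(F)cc(OCOC)cc2OCOC)cc2ccoc12 | intermediate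
14 | (2S)-5,7-bis(methoxymethoxy)-2-[7-(3-methylbut-2-en-1-yl)-1-benzofuran-5-yl]-2,3-dihydro-4H-chromen-4-one | CC(C)=CCc1cc([C@@H]2CC(=O)c3c(OCOC)cc(OCOC)cc3O2)cc2ccoc12 | intermediate
15 | abyssinoflavanone VI, (2S)-5,7-dihydroxy-2-[7-(3-methylbut-2-en-1-yl)-1-benzofuran-5-yl]-2,3-dihydro-4H-chromen-4-one | CC(C)=CCc1cc([C@@H]2CC(=O)c3c(O)cc(O)cc3O2)cc2ccoc12 | target

**Step count and risks**
Total steps: 9. Longest linear sequence: 7 (steps 1–5, 8, 9).

Steps most likely to fail:

1. Step 8. What may go wrong: retro-aldol cleavage of the lithium alkoxide (and re-addition without facial control) may outrun the SNAr closure, eroding enantiomeric purity and mass balance; deprotonation of the lactone α-CH2 or of benzofuran C2–H by the aryllithium may compete with acyl addition. The fallback reverses the order of bond formation (C–O first with inversion, C–C second), so that neither an aldolate nor an SNAr step is involved; it sets out from 6 and comes back at 14. Aldehyde 6 is taken through the same cyclocondensation with O-TMS-quinine to give (4R)-4-[7-(3-methylbut-2-en-1-yl)-1-benzofuran-5-yl]oxetan-2-one F1. Partial MOM protection of phloroglucinol (MOMCl 2 equiv, iPr2NEt, separation from the mono- and tri-ethers) gives 3,5-bis(methoxymethoxy)phenol F2. Its caesium phenoxide in DMF should open F1 at the benzylic carbon by SN2 alkyl–oxygen cleavage with inversion, the mode phenoxides show with β-lactones, to give (3S)-3-[3,5-bis(methoxymethoxy)phenoxy]-3-[7-(3-methylbut-2-en-1-yl)-1-benzofuran-5-yl]propanoic acid F3. Intramolecular Friedel–Crafts acylation of the phloroglucinol-type ring (TFAA, 2,6-di-tert-butylpyridine, CH2Cl2, 0 °C; the two positions ortho to the ether oxygen are equivalent) should then close the pyranone and give 14.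

2. Step 5. What may go wrong: the cycloaddition may be slow with an electron-rich aromatic aldehyde, facial control may be insufficient or of the unexpected sense, and the 4-aryl lactone may ionise and decarboxylate during isolation. The fallback sets the carbinol centre by reduction instead of cycloaddition; it sets out from 6 and comes back at 8. Roskamp homologation of 6 (ethyl diazoacetate, NbCl5 cat., CH2Cl2) should give ethyl 3-[7-(3-methylbut-2-en-1-yl)-1-benzofuran-5-yl]-3-oxopropanoate F4. Noyori–Ikariya transfer hydrogenation (RuCl[(S,S)-TsDPEN](p-cymene), HCO2H/Et3N) should give ethyl (3S)-3-hydroxy-3-[7-(3-methylbut-2-en-1-yl)-1-benzofuran-5-yl]propanoate F5, the aryl group directing as in aryl methyl ketones. Saponification (LiOH, THF/H2O) gives (3S)-3-hydroxy-3-[7-(3-methylbut-2-en-1-yl)-1-benzofuran-5-yl]propanoic acid F6, and lactonisation by carboxyl activation (PhSO2Cl, pyridine, 0 °C), which leaves the carbinol C–O bond intact, returns 8 with retention.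

3. Step 4. What may go wrong: allyl transposition at palladium may deliver the branched 1,1-dimethylallyl isomer alongside the prenyl arene, and the two are hard to separate. The fallback builds the prenyl group in two operations with no ambident allyl partner; it sets out from 5 and comes back at 6. Stille coupling of 5 with allyltributylstannane (Pd(PPh3)4, DMF, 90 °C) should give 7-(prop-2-en-1-yl)-1-benzofuran-5-carbaldehyde F7, and cross-metathesis of F7 with excess 2-methyl-2-butene (second-generation ruthenium benzylidene catalyst, CH2Cl2, 40 °C) should give 6.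

**Further compounds**
F1 | step 8 | (4R)-4-[7-(3-methylbut-2-en-1-yl)-1-benzofuran-5-yl]oxetan-2-one | CC(C)=CCc1cc([C@H]2CC(=O)O2)cc2ccoc12
F2 | step 8 | 3,5-bis(methoxymethoxy)phenol | COCOc1cc(O)cc(OCOC)c1
F3 | step 8 | (3S)-3-[3,5-bis(methoxymethoxy)phenoxy]-3-[7-(3-methylbut-2-en-1-yl)-1-benzofuran-5-yl]propanoic acid | CC(C)=CCc1cc([C@@H](Oc2cc(OCOC)cc(OCOC)c2)CC(=O)O)cc2ccoc12
F4 | step 5 | ethyl 3-[7-(3-methylbut-2-en-1-yl)-1-benzofuran-5-yl]-3-oxopropanoate | CCOC(=O)CC(=O)c1cc(CC=C(C)C)c2occc2c1
F5 | step 5 | ethyl (3S)-3-hydroxy-3-[7-(3-methylbut-2-en-1-yl)-1-benzofuran-5-yl]propanoate | CC(C)=CCc1cc([C@@H](O)CC(=O)OCC)cc2ccoc12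
F6 | step 5 | (3S)-3-hydroxy-3-[7-(3-methylbut-2-en-1-yl)-1-benzofuran-5-yl]propanoic acid | CC(C)=CCc1cc([C@@H](O)CC(=O)O)cc2ccoc12
F7 | step 4 | 7-(prop-2-en-1-yl)-1-benzofuran-5-carbaldehyde | C=CCc1cc(C=O)cc2ccoc12
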